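## Structural features

Prodelphinidin C2 (19) is a linear flavan-3-ol trimer. It has two gallocatechin units (top: phloroglucinol ring A, pyran ring C, pyrogallol ring B; middle: rings D, F and E in the same sense) and one catechin unit at the bottom (phloroglucinol ring G, catechol ring H and its own pyran ring). The units are joined by two C(sp3)–C(sp2) interflavan bonds, from C4 of ring C to C8 of ring D and from C4 of ring F to C8 of ring G. There are eight stereocentres: each upper unit holds a contiguous triad C2/C3/C4 (2,3-trans, 3,4-trans, all substituents equatorial), the bottom unit holds the pair C2/C3, and all three units share the 2R,3S sense. C4 of each upper unit is a diarylmethine whose two aryl rings both carry ortho oxygens, so the junctions are crowded. Fragile features are the fourteen phenols (air, base), the benzylic C2–O1 ethers and the interflavan bonds themselves, which heterolyse under acid, so the endgame must be neutral. The real difficulty is to make the two hindered C4–C8 junctions at the right site (C8, not C6), in the right number (trimer only) and with the 3,4-trans configuration beside a 2,3-trans pair, where a planar C4 cation gets only weak facial guidance. The key step exploits the fact that in each upper unit C4 is bonded to two phloroglucinol-type rings (C4a of its own ring A or D, and C8 of the ring below) while O1 sits ortho to C4a. C3 and C4 can therefore be the two carbons of an alkyne in an aryl propargyl ether (O1–C2–C3≡C4–aryl) with C2 as the only preset stereocentre, and ring A (or D) can close onto C4.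

## Logic of the disconnections

In one sentence: a double gold-catalysed 6-endo-dig hydroarylation turns 14, in which both interflavan carbon–carbon bonds already exist as aryl–alkyne bonds, into 16 by closing rings C and F.

19 to 18: the fourteen phenolic O–H bonds are traced back to O–benzyl bonds. Benzyl ethers are removed by neutral hydrogenolysis, which the acid-labile interflavan bonds tolerate. The forward step must cleave fourteen ethers without touching C2–O1 or C4–C8.

18 to 16: the C3–O and C4–H bonds of rings C and F are removed together. Four stereocentres (C3 and C4 of both upper units) collapse into two trisubstituted alkenes, and each is controlled by its own C2. The forward step must add H and OH syn, with oxygen at C3, on the face anti to the C2 aryl group, at two crowded alkenes.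

16 to 14 (key): the C4–C4a bonds of rings C and F are cut. Both pyran rings open, the two crowded junctions become linear aryl–alkyne bonds, and the site of attachment (C8 of rings D and G) is defined by where the alkynes sit. The forward step must close 6-endo rather than 5-exo, use arene carbon rather than ether oxygen as the nucleophile, and leave the two propargylic C–O bonds (future C2–O1) configurationally intact.

14 to 10 + 13: the C(sp)–C8 bond to ring G is cut. This separates the chiral-pool bottom unit as an aryl iodide from a terminal alkyne. The forward cross-coupling must proceed at a di-ortho-substituted, electron-rich iodide under conditions that do not isomerise the propargylic ether.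

13 to 12 to 11: the C8–I bond and four O–benzyl bonds are cut. The forward steps need C8 over C6 selectivity in the iodination and phenol over alcohol selectivity in the benzylation.

10 to 9 to 6 + 8: the C(sp)–C bond to ring D is cut, with a C–silyl cap on the alkyne of 8. The cap decides which alkyne couples first and is removed afterwards. The forward coupling must occur only between the free alkyne of 6 and the iodide of 8.

6 to 5 to 3 + 4, 8 to 3 + 7, and 7 to 4: the two propargylic C–O bonds (future C2–O1 of both gallocatechin units) are cut. Both units then come from one carbinol and one phenol, since rings B and E are identical. The forward etherification must invert cleanly at a benzylic, propargylic carbon, and the iodination of 4 must go ortho to the hydroxyl.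

3 to 1 + 2: the carbinol C–C(sp) bond is cut. The only reagent-controlled stereocentre of the route is reduced to an aldehyde and an alkyne; the forward addition must be enantioselective.

## Other disconnections considered

Alternative 1: the first plan that comes to mind cuts both C4–C8 bonds as cation plus arene. In the forward sense a Lewis acid (TMSOTf) ionises the C4-activated gallocatechin A1 (3-O-acetyl-4-(2-ethoxyethoxy)-penta-O-benzylgallocatechin), C8 of 12 captures the benzylic cation, and the coupling is repeated with a second equivalent of A1.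
- The nucleophile has two competing sites (C8 and C6), and every product is again a nucleophile, so chain length can only be held by stoichiometric excess.
- In the 2,3-trans series the planar C4 cation is guided only by an equatorial C3 substituent, so 3,4-trans selectivity is not structurally secured.
- A1 needs scarce enantiopure gallocatechin or its de novo synthesis plus a separate C4 oxidation.
- The chosen plan fixes site and chain length by the position of an iodide and relays configuration within each ring.

Alternative 2: cut C4–C8 at the flavylium oxidation level. The flavylium salt A2 would add C8 of 12 at C4 to give the 4-aryl-4H-chromene A3, and hydroboration of A3 would then relay C4 to C3 to C2.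
- The centre from which everything is relayed (C4) is formed in an intermolecular addition to a planar cation. The only chiral information is the remote catechin unit, so A3 is expected as a mixture of C4 epimers.
- Attack at C2 of A2 competes with attack at C4.
- In the chosen plan the controlling centre (C2) is set by a chiral catalyst before the units are joined.

Alternative 3: cut C4–C8 through a [3,3] shift. The 7-O-(1,3-diarylallyl) ether A4 would undergo an aromatic Claisen rearrangement with chair-like 1,3-transfer of chirality to the C8-allylated phenol A5. Asymmetric dihydroxylation of the styrene and acid-mediated closure of ring C would follow.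
- O7 has two ortho carbons (C6 and C8), so the regiochemical problem returns.
- A4 is a doubly activated allylic aryl ether that can ionise at the temperature of an aromatic Claisen rearrangement, which would leak configuration through an ion pair.
- 7-OH must first be differentiated from 5-OH.
- Each junction costs a rearrangement, a dihydroxylation and a cyclisation, against one coupling plus a shared ring closure and a shared hydroboration in the chosen plan.

Key step: step 11

Remark on the chemistry: in step 1 the antipode of the ProPhenol ligand is assumed to be the one that delivers the (S)-carbinol 3; the SMILES of 3 defines the required sense.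

## Steps

Step 1
Reactants: 1 3,4,5-tris(benzyloxy)benzaldehyde; 2 trimethylsilylacetylene
Product: 3 (S)-1-[3,4,5-tris(benzyloxy)phenyl]-3-(trimethylsilyl)prop-2-yn-1-ol
Conditions: Me2Zn (3 equiv), ProPhenol ligand (10 mol %), Ph3P=O (20 mol %), toluene, 0 °C to rt; then aq NH4Cl
Reagents that add atoms: none
Why: Catalytic enantioselective addition of a zinc alkynylide to a non-enolisable aryl aldehyde; the chiral dizinc pocket selects the aldehyde face and so sets the carbinol centre that becomes C2 of both gallocatechin units.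

Step 2
Reactants: 3 (S)-1-[3,4,5-tris(benzyloxy)phenyl]-3-(trimethylsilyl)prop-2-yn-1-ol; 4 3,5-bis(benzyloxy)phenol
Product: 5 (R)-{3-[3,5-bis(benzyloxy)phenoxy]-3-[3,4,5-tris(benzyloxy)phenyl]prop-1-yn-1-yl}trimethylsilane
Conditions: PPh3, DIAD, toluene, 0 °C to rt
Reagents that add atoms: none
Why: Mitsunobu etherification; SN2 attack of the phenoxide on the alkoxyphosphonium inverts the carbinol centre, the C-silyl group blocks SN2' attack at the alkyne terminus, and the 3,4,5-trioxygenated aryl group stabilises a benzylic cation only weakly, which disfavours an SN1 leak.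

Step 3
Reactants: 5 (R)-{3-[3,5-bis(benzyloxy)phenoxy]-3-[3,4,5-tris(benzyloxy)phenyl]prop-1-yn-1-yl}trimethylsilane
Product: 6 (S)-1,3-bis(benzyloxy)-5-{1-[3,4,5-tris(benzyloxy)phenyl]prop-2-yn-1-yloxy}benzene
Conditions: K2CO3 (0.2 equiv), MeOH/THF 1:1, 0 °C to rt
Reagents that add atoms: none
Why: Methanolysis of the alkynyl C–Si bond; the stereocentre is untouched and its descriptor changes only because ethynyl now ranks below the aryl group.

Step 4
Reactants: 4 3,5-bis(benzyloxy)phenol
Product: 7 3,5-bis(benzyloxy)-2-iodophenol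
Conditions: NIS (1.0 equiv), CH2Cl2, −40 °C, dark
Reagents that add atoms: N-iodosuccinimide, O=C1CCC(=O)N1I
Why: Electrophilic aromatic iodination; the two positions ortho to the hydroxyl are equivalent and flanked by the small OH, whereas the para position lies between two benzyloxy groups, so statistics and sterics favour the 2-iodide, and low temperature with one equivalent limits di-iodination.

Step 5
Reactants: 3 (S)-1-[3,4,5-tris(benzyloxy)phenyl]-3-(trimethylsilyl)prop-2-yn-1-ol; 7 3,5-bis(benzyloxy)-2-iodophenol
Product: 8 (R)-{3-[3,5-bis(benzyloxy)-2-iodophenoxy]-3-[3,4,5-tris(benzyloxy)phenyl]prop-1-yn-1-yl}trimethylsilane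
Conditions: PPh3, DIAD, toluene, 0 °C to rt
Reagents that add atoms: none
Why: Mitsunobu etherification with inversion as in step 2; the ortho-iodophenol is more acidic than 4 and therefore a good pronucleophile, and the iodide is placed ortho to the ether oxygen, which will become C8 of the middle unit.

Step 6
Reactants: 6 (S)-1,3-bis(benzyloxy)-5-{1-[3,4,5-tris(benzyloxy)phenyl]prop-2-yn-1-yloxy}benzene; 8 (R)-{3-[3,5-bis(benzyloxy)-2-iodophenoxy]-3-[3,4,5-tris(benzyloxy)phenyl]prop-1-yn-1-yl}trimethylsilane
Product: 9 trimethyl{(3R)-3-[3,5-bis(benzyloxy)-2-{(3R)-3-[3,5-bis(benzyloxy)phenoxy]-3-[3,4,5-tris(benzyloxy)phenyl]prop-1-yn-1-yl}phenoxy]-3-[3,4,5-tris(benzyloxy)phenyl]prop-1-yn-1-yl}silane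
Conditions: Pd(PPh3)2Cl2 (5 mol %), CuI (5 mol %), Et3N/THF 1:2, 40 °C, degassed
Reagents that add atoms: none
Why: Sonogashira coupling; oxidative addition occurs only at the C–I bond and only the free alkyne of 6 can form a copper acetylide, so the silyl-capped alkyne of 8 is a spectator and the order of the units is fixed; this bond is the future C4(ring C)–C8(ring D) junction.

Step 7
Reactants: 9 trimethyl{(3R)-3-[3,5-bis(benzyloxy)-2-{(3R)-3-[3,5-bis(benzyloxy)phenoxy]-3-[3,4,5-tris(benzyloxy)phenyl]prop-1-yn-1-yl}phenoxy]-3-[3,4,5-tris(benzyloxy)phenyl]prop-1-yn-1-yl}silane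
Product: 10 1,5-bis(benzyloxy)-2-{(3R)-3-[3,5-bis(benzyloxy)phenoxy]-3-[3,4,5-tris(benzyloxy)phenyl]prop-1-yn-1-yl}-3-{(1S)-1-[3,4,5-tris(benzyloxy)phenyl]prop-2-yn-1-yloxy}benzene
Conditions: K2CO3 (0.2 equiv), MeOH/THF 1:1, 0 °C to rt
Reagents that add atoms: none
Why: Methanolysis of the alkynyl C–Si bond under mild base that leaves the internal diaryl alkyne and both propargylic ethers untouched.

Step 8
Reactants: 11 (+)-catechin
Product: 12 5,7,3',4'-tetra-O-benzyl-(+)-catechin
Conditions: BnBr (4.4 equiv), K2CO3, DMF, 0 °C to rt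
Reagents that add atoms: benzyl bromide, BrCc1ccccc1
Why: Williamson etherification; carbonate deprotonates only the four phenols, so the secondary 3-OH stays free and the two stereocentres of the chiral pool are untouched.

Step 9
Reactants: 12 5,7,3',4'-tetra-O-benzyl-(+)-catechin
Product: 13 8-iodo-5,7,3',4'-tetra-O-benzyl-(+)-catechin
Conditions: NIS (1.05 equiv), CH2Cl2, −20 to 0 °C, dark
Reagents that add atoms: N-iodosuccinimide, O=C1CCC(=O)N1I
Why: Electrophilic aromatic iodination at C8, the more reactive of the two free positions of a 5,7-di-O-benzyl flavan ring (the selectivity known for bromination with NBS); the dialkoxyphenyl ring H is far less activated.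

Step 10
Reactants: 10 1,5-bis(benzyloxy)-2-{(3R)-3-[3,5-bis(benzyloxy)phenoxy]-3-[3,4,5-tris(benzyloxy)phenyl]prop-1-yn-1-yl}-3-{(1S)-1-[3,4,5-tris(benzyloxy)phenyl]prop-2-yn-1-yloxy}benzene; 13 8-iodo-5,7,3',4'-tetra-O-benzyl-(+)-catechin
Product: 14 linear diyne in which the terminal alkyne of 10 is bonded to C8 of the catechin unit (both propargylic centres R; catechin unit 2R,3S)
Conditions: Pd(PPh3)2Cl2 (5 mol %), CuI (5 mol %), Et3N/DMF 1:2, 50 °C, degassed
Reagents that add atoms: none
Why: Sonogashira coupling at the only aryl iodide; the new C(sp)–C8 bond is the future C4(ring F)–C8(ring G) junction, made without any C4 cation and therefore with no choice of site or chain length.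

Step 11
Reactants: 14 linear diyne in which the terminal alkyne of 10 is bonded to C8 of the catechin unit
Product: 16 bis(2H-chromene) trimer (rings C and F closed; both chromene C2 centres S), via ring-C-closed monochromene 15 (not isolated)
Conditions: [(2-biphenylyl)(t-Bu)2P]Au(NCMe)SbF6 (10 mol %), 2,6-di-tert-butylpyridine (10 mol %), 4 Å MS, CH2Cl2 (0.01 M), rt, dark
Reagents that add atoms: none
Why: The cationic monovalent gold complex binds each alkyne as a π-acid, the alkyne carbon that carries the trioxygenated aryl ring (ring D for the upper alkyne, ring G for the lower) takes on vinyl-cation character, the ortho carbon of the phloroglucinol-type aryl ether adds to it anti to gold, and rearomatisation followed by protodeauration releases the 2H-chromene and the catalyst. The closest known reaction type is the gold- or platinum-catalysed intramolecular hydroarylation of aryl propargyl ethers to 2H-chromenes, 4-aryl examples included, run here twice in one molecule. Ring C is closed 6-endo-dig by ring A and ring F is closed 6-endo-dig by ring D, each closure forming the C4–C4a bond. No stereocentre is formed: the two propargylic centres are spectators that become C2 of the two chromenes, and C3 and C4 are set from them in step 12; rotamers about the two hindered aryl–vinyl bonds may appear but are not stereochemical liabilities. The step needs 6-endo over 5-exo closure, which the aryl polarisation of each alkyne and the strain of an exocyclic alkylidene dihydrobenzofuran secure. It needs carbon over oxygen attack, since ether oxygens sit ortho to both alkynes on rings D and G, and this is secured by the far higher nucleophilicity of an arene carbon that is ortho or para to three oxygens, by its attack at the electronically preferred alkyne carbon and by room temperature. It needs one site on ring D, which is secured because the other ortho position already carries the upper alkyne, so that the 4→8 connectivity is written into 16 by construction. It needs the C2–O bonds to stay intact, for which a non-oxophilic catalyst, molecular sieves and a hindered pyridine keep protic acid away; either ring may close first (15 shows ring C closed) and both orders converge.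

Step 12
Reactants: 16 bis(2H-chromene) trimer (rings C and F closed; both chromene C2 centres S)
Product: 18 tetradeca-O-benzyl prodelphinidin C2 (three free 3-OH groups), via tris(borane) adduct 17 (not isolated)
Conditions: BH3·THF (10 equiv), THF, 0 to 40 °C; then 3 M NaOH, 30% H2O2, 0 °C to rt
Reagents that add atoms: hydrogen peroxide, OO
Why: Hydroboration–oxidation; boron adds to C3 (less substituted, non-benzylic) and hydrogen to C4 in a syn four-centre addition on the face anti to the C2 aryl group, and oxidation goes with retention, so each C2 sets its own C3 (OH trans to the C2 aryl) and C4 (H cis to OH, interflavan bond 3,4-trans), as is established for flav-3-enes giving 2,3-trans-flavan-3-ols. The free 3-OH of the bottom unit is carried as its borate and returns on work-up.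

Step 13
Reactants: 18 tetradeca-O-benzyl prodelphinidin C2 (three free 3-OH groups)
Product: 19 prodelphinidin C2
Conditions: H2 (1 atm), Pd(OH)2/C, THF/MeOH/H2O, rt
Reagents that add atoms: none
Why: Hydrogenolysis of the fourteen benzyl ethers under neutral conditions, which the cyclic C2–O1 ethers and the acid-labile interflavan bonds of flavans tolerate; no stereocentre is involved, and degassed solvents protect the free polyphenol.

## Compound list

1 | 3,4,5-tris(benzyloxy)benzaldehyde | O=Cc1cc(OCc5ccccc5)c(OCc5ccccc5)c(OCc5ccccc5)c1 | starting material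
2 | trimethylsilylacetylene | C#C[Si](C)(C)C | starting material
3 | (S)-1-[3,4,5-tris(benzyloxy)phenyl]-3-(trimethylsilyl)prop-2-yn-1-ol | O[C@@H](c1cc(OCc5ccccc5)c(OCc5ccccc5)c(OCc5ccccc5)c1)C#C[Si](C)(C)C | intermediate
4 | 3,5-bis(benzyloxy)phenol | Oc1cc(OCc5ccccc5)cc(OCc5ccccc5)c1 | starting material
5 | (R)-{3-[3,5-bis(benzyloxy)phenoxy]-3-[3,4,5-tris(benzyloxy)phenyl]prop-1-yn-1-yl}trimethylsilane | c5ccccc5COc1cc(OCc5ccccc5)cc(c1)O[C@H](c1cc(OCc5ccccc5)c(OCc5ccccc5)c(OCc5ccccc5)c1)C#C[Si](C)(C)C | intermediate
6 | (S)-1,3-bis(benzyloxy)-5-{1-[3,4,5-tris(benzyloxy)phenyl]prop-2-yn-1-yloxy}benzene | c5ccccc5COc1cc(OCc5ccccc5)cc(c1)O[C@H](c1cc(OCc5ccccc5)c(OCc5ccccc5)c(OCc5ccccc5)c1)C#C | intermediate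
7 | 3,5-bis(benzyloxy)-2-iodophenol | Oc1cc(OCc5ccccc5)cc(OCc5ccccc5)c1I | intermediate
8 | (R)-{3-[3,5-bis(benzyloxy)-2-iodophenoxy]-3-[3,4,5-tris(benzyloxy)phenyl]prop-1-yn-1-yl}trimethylsilane | Ic1c(OCc5ccccc5)cc(OCc5ccccc5)cc1O[C@H](c1cc(OCc5ccccc5)c(OCc5ccccc5)c(OCc5ccccc5)c1)C#C[Si](C)(C)C | intermediate
9 | trimethyl{(3R)-3-[3,5-bis(benzyloxy)-2-{(3R)-3-[3,5-bis(benzyloxy)phenoxy]-3-[3,4,5-tris(benzyloxy)phenyl]prop-1-yn-1-yl}phenoxy]-3-[3,4,5-tris(benzyloxy)phenyl]prop-1-yn-1-yl}silane | c5ccccc5COc1cc(OCc5ccccc5)cc(c1)O[C@H](c1cc(OCc5ccccc5)c(OCc5ccccc5)c(OCc5ccccc5)c1)C#Cc1c(OCc5ccccc5)cc(OCc5ccccc5)cc1O[C@H](c1cc(OCc5ccccc5)c(OCc5ccccc5)c(OCc5ccccc5)c1)C#C[Si](C)(C)C | intermediate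
10 | 1,5-bis(benzyloxy)-2-{(3R)-3-[3,5-bis(benzyloxy)phenoxy]-3-[3,4,5-tris(benzyloxy)phenyl]prop-1-yn-1-yl}-3-{(1S)-1-[3,4,5-tris(benzyloxy)phenyl]prop-2-yn-1-yloxy}benzene | c5ccccc5COc1cc(OCc5ccccc5)cc(c1)O[C@H](c1cc(OCc5ccccc5)c(OCc5ccccc5)c(OCc5ccccc5)c1)C#Cc1c(OCc5ccccc5)cc(OCc5ccccc5)cc1O[C@H](c1cc(OCc5ccccc5)c(OCc5ccccc5)c(OCc5ccccc5)c1)C#C | intermediate
11 | (+)-catechin, (2R,3S) | O[C@H]1Cc2c(O)cc(O)cc2O[C@@H]1c1ccc(O)c(O)c1 | starting material
12 | 5,7,3',4'-tetra-O-benzyl-(+)-catechin | O[C@H]1Cc2c(OCc5ccccc5)cc(OCc5ccccc5)cc2O[C@@H]1c1ccc(OCc5ccccc5)c(OCc5ccccc5)c1 | intermediate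
13 | 8-iodo-5,7,3',4'-tetra-O-benzyl-(+)-catechin | O[C@H]1Cc2c(OCc5ccccc5)cc(OCc5ccccc5)c(I)c2O[C@@H]1c1ccc(OCc5ccccc5)c(OCc5ccccc5)c1 | intermediate
14 | linear diyne: terminal alkyne of 10 bonded to C8 of the tetra-O-benzylcatechin unit; both propargylic centres R, catechin unit 2R,3S | c5ccccc5COc1cc(OCc5ccccc5)cc(c1)O[C@H](c1cc(OCc5ccccc5)c(OCc5ccccc5)c(OCc5ccccc5)c1)C#Cc1c(OCc5ccccc5)cc(OCc5ccccc5)cc1O[C@H](c1cc(OCc5ccccc5)c(OCc5ccccc5)c(OCc5ccccc5)c1)C#Cc1c(OCc5ccccc5)cc(OCc5ccccc5)c2c1O[C@H](c1ccc(OCc5ccccc5)c(OCc5ccccc5)c1)[C@@H](O)C2 | intermediate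
15 | monochromene: ring C closed to a (2S)-5,7-bis(benzyloxy)-2-[3,4,5-tris(benzyloxy)phenyl]-2H-chromen-4-yl group on ring D; lower (R)-propargylic ether and alkyne unchanged | c5ccccc5COc1cc(OCc5ccccc5)c2c(c1)O[C@H](c1cc(OCc5ccccc5)c(OCc5ccccc5)c(OCc5ccccc5)c1)C=C2c1c(OCc5ccccc5)cc(OCc5ccccc5)cc1O[C@H](c1cc(OCc5ccccc5)c(OCc5ccccc5)c(OCc5ccccc5)c1)C#Cc1c(OCc5ccccc5)cc(OCc5ccccc5)c2c1O[C@H](c1ccc(OCc5ccccc5)c(OCc5ccccc5)c1)[C@@H](O)C2 | intermediate
16 | bis(2H-chromene) trimer: top (2S)-flav-3-ene bonded through C4 to C8 of the middle (2S)-flav-3-ene, itself bonded through C4 to C8 of the (2R,3S)-tetra-O-benzylcatechin unit | c5ccccc5COc1cc(OCc5ccccc5)c2c(c1)O[C@H](c1cc(OCc5ccccc5)c(OCc5ccccc5)c(OCc5ccccc5)c1)C=C2c1c(OCc5ccccc5)cc(OCc5ccccc5)c2c1O[C@H](c1cc(OCc5ccccc5)c(OCc5ccccc5)c(OCc5ccccc5)c1)C=C2c1c(OCc5ccccc5)cc(OCc5ccccc5)c2c1O[C@H](c1ccc(OCc5ccccc5)c(OCc5ccccc5)c1)[C@@H](O)C2 | intermediate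
17 | tris(borane) adduct of 16: BH2 at C3 of both upper units (trans to the C2 aryl, H at C4 cis to boron), bottom unit as 3-O–BH2 | c5ccccc5COc1cc(OCc5ccccc5)c2c(c1)O[C@H](c1cc(OCc5ccccc5)c(OCc5ccccc5)c(OCc5ccccc5)c1)[C@@H](B)[C@@H]2c1c(OCc5ccccc5)cc(OCc5ccccc5)c2c1O[C@H](c1cc(OCc5ccccc5)c(OCc5ccccc5)c(OCc5ccccc5)c1)[C@@H](B)[C@@H]2c1c(OCc5ccccc5)cc(OCc5ccccc5)c2c1O[C@H](c1ccc(OCc5ccccc5)c(OCc5ccccc5)c1)[C@@H](OB)C2 | intermediate
18 | tetradeca-O-benzyl prodelphinidin C2: all fourteen phenols as benzyl ethers, three free 3-OH; every unit 2R,3S, both interflavan bonds 4α (3,4-trans) to C8 | c5ccccc5COc1cc(OCc5ccccc5)c2c(c1)O[C@H](c1cc(OCc5ccccc5)c(OCc5ccccc5)c(OCc5ccccc5)c1)[C@@H](O)[C@@H]2c1c(OCc5ccccc5)cc(OCc5ccccc5)c2c1O[C@H](c1cc(OCc5ccccc5)c(OCc5ccccc5)c(OCc5ccccc5)c1)[C@@H](O)[C@@H]2c1c(OCc5ccccc5)cc(OCc5ccccc5)c2c1O[C@H](c1ccc(OCc5ccccc5)c(OCc5ccccc5)c1)[C@@H](O)C2 | intermediate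
19 | prodelphinidin C2, gallocatechin-(4α→8)-gallocatechin-(4α→8)-catechin | Oc1cc(O)c2c(c1)O[C@H](c1cc(O)c(O)c(O)c1)[C@@H](O)[C@@H]2c1c(O)cc(O)c2c1O[C@H](c1cc(O)c(O)c(O)c1)[C@@H](O)[C@@H]2c1c(O)cc(O)c2c1O[C@H](c1ccc(O)c(O)c1)[C@@H](O)C2 | target

## Step count, longest linear sequence and least certain steps

Total: 13 steps. Longest linear sequence: 9 steps (steps 1, 2, 3, 6, 7, 10, 11, 12, 13).

Step 11 (key step). Three processes are most likely to go wrong:
- 5-endo attack of an ether oxygen that sits ortho to an activated alkyne, followed by loss or migration of its O-substituent, which leads towards benzofurans;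
- heterolysis of a propargylic C–O bond under adventitious acid, with loss of configuration at the future C2;
- a stalled second closure in the crowded half-cyclised molecule.

The fallback closes the rings one at a time on simpler substrates and sets out from 9. The same gold catalyst is applied to 9, where only the aryl-substituted alkyne is a good π-acid substrate (the silyl-capped alkyne is shielded and unpolarised) and the bottom unit with its own ortho oxygens is still absent. This should give the ring-C-closed silyl alkyne F1. Methanolysis (K2CO3, MeOH/THF) gives the ring-C-closed terminal alkyne F2. Sonogashira coupling of F2 with 13 gives 15, now isolated, and a second hydroarylation, for which a different π-acid such as PtCl4 in dioxane can be chosen independently, returns to the route at 16.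

Step 12. The two alkenes are trisubstituted and flanked by ortho-substituted aryl rings, so slow hydroboration is possible. Incomplete facial control at one of the two chromenes would give C3/C4 epimers, and loss of the β-oxygen from the C3 borane (opening of the pyran ring) is a further risk. The fallback abandons the late double hydroboration and uses the same chemistry on an uncrowded monomer, followed by classical cationic coupling; it sets out from 6 and 12.
- Gold-catalysed hydroarylation of 6 gives the monomeric (S)-5,7-bis(benzyloxy)-2-[3,4,5-tris(benzyloxy)phenyl]-2H-chromene F3.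
- Hydroboration–oxidation of F3, the precedented unhindered case, gives 5,7,3',4',5'-penta-O-benzyl-(+)-gallocatechin F4.
- Oxidation at C4 with DDQ in the presence of 2-ethoxyethanol gives the 4-(2-ethoxyethoxy) ether F5.
- TMSOTf in CH2Cl2 at −78 °C with an excess of 12 gives the gallocatechin-(4α→8)-catechin nona-O-benzyl dimer F6.
- A second TMSOTf- or AgOTf-mediated coupling of F5 with F6 returns to the route at 18.

Step 4. Iodination may occur at the position para to the hydroxyl (between the two benzyloxy groups) or twice, because all three free positions are activated. The fallback fixes the site by directed metalation and sets out from 4. Carbamoylation (ClC(O)NEt2, K2CO3, MeCN) gives 3,5-bis(benzyloxy)phenyl N,N-diethylcarbamate F7. Lithiation with s-BuLi/TMEDA in THF at −78 °C occurs at the carbon between the carbamate and a benzyloxy group, and an iodine quench at that temperature gives 3,5-bis(benzyloxy)-2-iodophenyl N,N-diethylcarbamate F8. Hydrolysis (KOH, EtOH, reflux) returns to the route at 7.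

Step 2 (the same concern applies to step 5). Partial ionisation of the benzylic, propargylic alkoxyphosphonium would erode the configuration that defines C2. The fallback forms the aryl–oxygen bond instead, so the carbinol C–O bond is never broken; it sets out from 1 and 2. Step 1 is run with the other ligand antipode to give (R)-1-[3,4,5-tris(benzyloxy)phenyl]-3-(trimethylsilyl)prop-2-yn-1-ol F9. Palladium-catalysed C–O coupling of F9 with commercial 1-bromo-3,5-bis(benzyloxy)benzene ([Pd(cinnamyl)Cl]2, a bulky biaryl di-tert-butylphosphine, Cs2CO3, toluene, 90 °C) proceeds with retention and returns to the route at 5.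

Step 6. Oxidative addition at the di-ortho-substituted, electron-rich iodide of 8 may be slow enough for oxidative homocoupling of 6 or base-mediated propargyl–allenyl isomerisation to compete. The fallback couples before the bulky ether is in place and sets out from 6 and 7. Sonogashira coupling of 6 with the free iodophenol 7 at room temperature gives the ortho-alkynylphenol F10. It is kept cold and metal-free after work-up to avoid closure to a benzofuran. Mitsunobu etherification of F10 with 3 returns to the route at 9.

## Further compounds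

F1 | step 11 | ring-C-closed silyl alkyne: (2S)-2H-chromen-4-yl group on ring D, (R)-propargylic ether with C-silyl alkyne | c5ccccc5COc1cc(OCc5ccccc5)c2c(c1)O[C@H](c1cc(OCc5ccccc5)c(OCc5ccccc5)c(OCc5ccccc5)c1)C=C2c1c(OCc5ccccc5)cc(OCc5ccccc5)cc1O[C@H](c1cc(OCc5ccccc5)c(OCc5ccccc5)c(OCc5ccccc5)c1)C#C[Si](C)(C)C
F2 | step 11 | ring-C-closed terminal alkyne: F1 without the silyl group | c5ccccc5COc1cc(OCc5ccccc5)c2c(c1)O[C@H](c1cc(OCc5ccccc5)c(OCc5ccccc5)c(OCc5ccccc5)c1)C=C2c1c(OCc5ccccc5)cc(OCc5ccccc5)cc1O[C@H](c1cc(OCc5ccccc5)c(OCc5ccccc5)c(OCc5ccccc5)c1)C#C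
F3 | step 12 | (S)-5,7-bis(benzyloxy)-2-[3,4,5-tris(benzyloxy)phenyl]-2H-chromene | c5ccccc5COc1cc(OCc5ccccc5)c2c(c1)O[C@H](c1cc(OCc5ccccc5)c(OCc5ccccc5)c(OCc5ccccc5)c1)C=C2
F4 | step 12 | 5,7,3',4',5'-penta-O-benzyl-(+)-gallocatechin, (2R,3S) | c5ccccc5COc1cc(OCc5ccccc5)c2c(c1)O[C@H](c1cc(OCc5ccccc5)c(OCc5ccccc5)c(OCc5ccccc5)c1)[C@@H](O)C2
F5 | step 12 | (2R,3S,4S)-4-(2-ethoxyethoxy)-5,7,3',4',5'-penta-O-benzylgallocatechin (configuration at C4 is lost on ionisation) | c5ccccc5COc1cc(OCc5ccccc5)c2c(c1)O[C@H](c1cc(OCc5ccccc5)c(OCc5ccccc5)c(OCc5ccccc5)c1)[C@@H](O)[C@H]2OCCOCC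
F6 | step 12 | penta-O-benzylgallocatechin-(4α→8)-tetra-O-benzylcatechin | c5ccccc5COc1cc(OCc5ccccc5)c2c(c1)O[C@H](c1cc(OCc5ccccc5)c(OCc5ccccc5)c(OCc5ccccc5)c1)[C@@H](O)[C@@H]2c1c(OCc5ccccc5)cc(OCc5ccccc5)c2c1O[C@H](c1ccc(OCc5ccccc5)c(OCc5ccccc5)c1)[C@@H](O)C2
F7 | step 4 | 3,5-bis(benzyloxy)phenyl N,N-diethylcarbamate | CCN(CC)C(=O)Oc1cc(OCc5ccccc5)cc(OCc5ccccc5)c1
F8 | step 4 | 3,5-bis(benzyloxy)-2-iodophenyl N,N-diethylcarbamate | CCN(CC)C(=O)Oc1cc(OCc5ccccc5)cc(OCc5ccccc5)c1I
F9 | step 2 | (R)-1-[3,4,5-tris(benzyloxy)phenyl]-3-(trimethylsilyl)prop-2-yn-1-ol | O[C@H](c1cc(OCc5ccccc5)c(OCc5ccccc5)c(OCc5ccccc5)c1)C#C[Si](C)(C)C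
F10 | step 6 | 3,5-bis(benzyloxy)-2-{(3R)-3-[3,5-bis(benzyloxy)phenoxy]-3-[3,4,5-tris(benzyloxy)phenyl]prop-1-yn-1-yl}phenol | c5ccccc5COc1cc(OCc5ccccc5)cc(c1)O[C@H](c1cc(OCc5ccccc5)c(OCc5ccccc5)c(OCc5ccccc5)c1)C#Cc1c(OCc5ccccc5)cc(OCc5ccccc5)cc1O
A1 | alternative 1 | (2R,3S,4S)-3-O-acetyl-4-(2-ethoxyethoxy)-5,7,3',4',5'-penta-O-benzylgallocatechin | c5ccccc5COc1cc(OCc5ccccc5)c2c(c1)O[C@H](c1cc(OCc5ccccc5)c(OCc5ccccc5)c(OCc5ccccc5)c1)[C@@H](OC(C)=O)[C@H]2OCCOCC
A2 | alternative 2 | 5,7-bis(benzyloxy)-2-[3,4,5-tris(benzyloxy)phenyl]chromenylium hexafluorophosphate | c5ccccc5COc1cc(OCc5ccccc5)c2ccc(-c3cc(OCc5ccccc5)c(OCc5ccccc5)c(OCc5ccccc5)c3)[o+]c2c1.F[P-](F)(F)(F)(F)F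
A3 | alternative 2 | 4-(tetra-O-benzylcatechin-8-yl)-5,7-bis(benzyloxy)-2-[3,4,5-tris(benzyloxy)phenyl]-4H-chromene, drawn as the C4 epimer that is needed | c5ccccc5COc1cc(OCc5ccccc5)c2c(c1)OC(c1cc(OCc5ccccc5)c(OCc5ccccc5)c(OCc5ccccc5)c1)=C[C@@H]2c1c(OCc5ccccc5)cc(OCc5ccccc5)c2c1O[C@H](c1ccc(OCc5ccccc5)c(OCc5ccccc5)c1)[C@@H](O)C2
A4 | alternative 3 | 5,3',4'-tri-O-benzyl-(+)-catechin 7-O-[(E)-3-[2,4-bis(benzyloxy)-6-(methoxymethoxy)phenyl]-1-[3,4,5-tris(benzyloxy)phenyl]allyl] ether | O[C@H]1Cc2c(OCc5ccccc5)cc(O[C@@H](c3cc(OCc5ccccc5)c(OCc5ccccc5)c(OCc5ccccc5)c3)/C=C/c3c(OCc5ccccc5)cc(OCc5ccccc5)cc3OCOC)cc2O[C@@H]1c1ccc(OCc5ccccc5)c(OCc5ccccc5)c1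
A5 | alternative 3 | 8-[(E)-1-[2,4-bis(benzyloxy)-6-(methoxymethoxy)phenyl]-3-[3,4,5-tris(benzyloxy)phenyl]allyl]-5,3',4'-tri-O-benzyl-(+)-catechin with free 7-OH | COCOc1cc(OCc5ccccc5)cc(OCc5ccccc5)c1[C@H](/C=C/c1cc(OCc5ccccc5)c(OCc5ccccc5)c(OCc5ccccc5)c1)c1c(O)cc(OCc5ccccc5)c2c1O[C@H](c1ccc(OCc5ccccc5)c(OCc5ccccc5)c1)[C@@H](O)C2
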